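The fall of solid substrate per volume stays the same when the charge changes: the alpha run, charged with 20 mM, loses 0.182 mM min⁻¹ up to its last reading, and the delta run, charged with 10 mM, loses 0.191 mM min⁻¹.

| flask | solid substrate | remark | time |
|---|---|---|---|
| alpha | 20 mM | the very flask that is asked about, followed so far |  |
| delta | 10 mM | run made earlier |  |
| flask | 20 mM |  | 15 min |

| run | time / min | solid substrate / % | ring / % |
|---|---|---|---|
| alpha | 0.667 | 98.9 | 1.2 |
| alpha | 2.00 | 97.7 | 2.0 |
| alpha | 4.00 | 95.8 | 2.5 |
| alpha | 5.00 | 95.7 | 1.4 |
| alpha | 8.00 | 92.7 | 1.4 |
| delta | 1.00 | 98.3 | 0 |
| delta | 2.50 | 95.3 | 3.7 |
| delta | 5.00 | 91.0 | 4.4 |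
| delta | 8.00 | 86.1 | 4.7 |
| delta | 10.0 | 80.9 | 4.7 |

(each reading ± 1 percentage point)

1. which holds at 15 min: what has brought the reaction to rest, or that it has not come to rest (for what has run out or reacted, a solid counts together with what of it has only dissolved) (it is still moving / all of the solid substrate has reacted / forward and back rates have come level)
2. part of the solid substrate that has turned into other species by 15 min (what has only dissolved does not count)
3. amount of ring at 15 min, in percent of the solid substrate charged

- given per volume of solution although it is solid: solid substrate
- the numbers in the tables scatter by 1 percentage point (one standard deviation)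
- at the start none of the solid substrate is in solution
- what has only dissolved of solid substrate counts as not reacted
- the reaction counts as stopped when no species that holds the solid substrate changes by six tenths of a point or more over the second half of the time

The feed rate F, the mean of these two falls in concentration per minute, is 0.187 mM min⁻¹; the loss is zero order in the charge. Replacing the curve by this straight line costs little: in the delta run at 5.00 min the line misses the reading by 0.34 percentage points, less than the scatter of 1 point.

In the first instants of the alpha run, ring is already read at 1.2 % after 0.667 min. In the middle, ring in the delta run reads 3.7 % at 2.50 min, then 4.7 % at 8.00 min and 4.7 % at 10.0 min, while the solid keeps falling. At 8.00 min the alpha run has a gap of 5.9 points in neither column.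

At F the charge of the flask lasts 107 min, longer than the 15 min asked, so the line holds to the end. It leaves 86.0 % as solid, a loss of 14.0 %, and the solid still falls 7 points over the second half, so the flask is still moving. Conversion is that loss less what has only dissolved. The ring reading of 0.470 mM in the delta run, held as a concentration, gives 2.35 % here.

The forecast extends the same line and also holds ring as a concentration: it gives it is still moving, with 14 % converted and 2 % of ring, and says “it stays linear with no sign of slowing”.

The flask gives it is still moving, with 11.4 % converted and 3.34 % of ring.

    starting material ⇌ ring (K = 1.10, k = 0.0370 s⁻¹)
    2 starting material → open dimer (k = 2.70 M⁻¹ s⁻¹)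
    starting material + open dimer → open trimer (k = 26.0 M⁻¹ s⁻¹)
    solid substrate ⇌ starting material, rate k4*(cs4 - [starting material]) while solid is left; crystals form when [starting material] > cs4 (solubility = 6.30 mM, k = 5.50 × 10⁻⁴ s⁻¹)

At 15.0 min the flask holds 85.5 % as solid substrate, where the line gave 86.0 %, and 3.05 % of its charge is starting material that has only dissolved. The same flask charged with 80 mM loses 3.51 % at F, which leaves 96.5 % as solid, and it holds 96.4 %.

The earlier runs and the new flask are calculated with constants of no real substance, noise included.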